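If I book each mole of G to where it ends, one entry of the ledger stands still, and I can freeze it.

| flask | G | remark | time |
|---|---|---|---|
| south-east | 0.088 M | run made earlier |  |
| ochre | 0.080 M |  | 5.0 min |
| red | 0.12 M |  | 5.0 min |
| blue | 0.20 M |  | 5.0 min |

south-east run (percent of the G charged)

| time / min | D / % | X / % |
|---|---|---|
| 0.250 | 37.8 | 57.2 |
| 0.417 | 35.4 | 59.1 |
| 0.667 | 31.3 | 59.0 |
| 1.00 | 25.7 | 56.9 |
| 2.00 | 16.8 | 55.8 |
| 3.00 | 12.1 | 59.6 |

(each reading ± 1 percentage point)

- share of D in all that became D or X or J for ochre, red, blue, in this order
- the course of these numbers from the first flask to the last (rises, then falls / hardly changes / rises all the way / falls, then rises / falls all the way)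

- the numbers in the tables scatter with a standard deviation of 1 percentage point
- "hardly changes" means that all values lie within two and a half points (for a concentration: within two and a half percent of the largest)

In the south-east run G is the substrate, and D and X are read while J is not. At the first reading D and X together already hold 95.0 % of the charge. The first entry is X: its readings show no trend and average 57.9 %, so I freeze it there. The second entry is s, the D-side share, meaning the part of the charge that does not end as X (a branching fraction): 42.1 %. The third entry divides s between D and J. D reads 12.1 % at 3.00 min while X holds, so I book J by difference at 30.0 %, the entry that makes the books add up to the charge. The asked share is therefore D as a part of the charge.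

My own reckoning continues the last step of the south-east run. From 2.00 min to 3.00 min D keeps 0.720 of itself, and applying that ratio over the 2.00 min still to go gives 6.28 % at 5.0 min. One run at one charge cannot show the orders, so I assume that percentages carry over and give each flask this figure.

The forecast gives 4.8 %, 4.8 % and 4.8 %, a course that hardly changes, on the ground that “both branches have the same order, which gives a constant split”. My figure stands higher, but the course is the same.

The flasks give 8.09 %, 8.09 % and 8.09 %, and the course hardly changes. The forecast holds within its margins.

    G → X (k = 0.190 /s)
    D ⇌ J (K = 5.40, k = 0.00883 /s)
    G → D (k = 0.136 /s)
    G → L (k = 2.45 × 10⁻⁶ /s)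

In ochre at 5.00 min, D is 19.2 % of s. The reverse step, J to D, is the main reason D stands at that height: without it, ochre keeps 3.03 %, which is 7.20 % of s. Blue shows the same lift of 5.1 percentage points: 8.09 % with the step and 3.03 % without it, which is 7.20 % of s.

The numbers in the tables were generated by integration on assumed constants, and the scatter is random.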